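**Retrosynthetic overview**

1. The last steps free the C15 acid from its tert-butyl ester, put the angelate on the 8β-alcohol, and invert C8 through the 8-ketone, because the ring closure needs the 8α-silyloxy epimer as its control element.
2. The key step unravels the cyclohexane and the γ-lactone together to an open-chain (Z)-enal that carries a 2-(methoxycarbonyl)allylboronate. Allylboration closes C6–C7 (ten-membered ring), the borate lactonises, and a Cope ring contraction of the cyclodeca-1(10),4-diene closes C5–C10. This copies the presumed germacranolide → elemanolide biogenesis.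
3. Enabling feature: the cyclohexane carries on the adjacent ring carbons C10 and C5 a vinyl and a 1-carboxyvinyl group, together the hexa-1,5-diene C2=C1–C10–C5–C4=C3 (Cope retron of a ten-membered ring). C7, next to carbinol C6, carries the methylene acyl unit C13=C11–C12 of the lactone (retron of a 2-carboalkoxyallyl nucleophile plus an aldehyde).
4. The open chain comes from two ynoates whose cis-hydroalumination sets both trisubstituted enoate geometries. They are joined by B-alkyl Suzuki–Miyaura coupling; C1=C10 comes from carboalumination and C8 from a catalytic asymmetric propargylation.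
5. Ring order: ten-membered carbocycle, then γ-lactone, then cyclohexane by contraction of the ten-membered ring, all in one flask.

Key step: step 12

Numbering: elemane/germacrane numbers are used throughout (C1=C2 vinyl and C14 methyl on C10; C3=C4 with C15 on C5; lactone O on C6; C11(=C13)–C12 on C7; O-acyl on C8).

Assumption: the (S)-configured phosphoric acid of step 3 is taken to give the (S)-carbinol with the ynal, as with aryl and alkenyl aldehydes; if the sense is opposite, the (R)-acid is used.

**Step 1**
Reactants: 1 4-methoxybenzyl propargyl ether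
Product: 3 tert-butyl 4-[(4-methoxybenzyl)oxy]but-2-ynoate, via lithium acetylide 2 (not isolated)
Conditions: n-BuLi, THF, −78 °C; Boc2O, −78 → 0 °C
Reagents that add atoms: di-tert-butyl dicarbonate, CC(C)(C)OC(=O)OC(=O)OC(C)(C)C
Why: C-acylation of a lithium acetylide with Boc2O is a standard route to tert-butyl alk-2-ynoates, and the PMB ether is inert to n-BuLi at −78 °C.

**Step 2**
Reactants: 3 tert-butyl 4-[(4-methoxybenzyl)oxy]but-2-ynoate
Product: 5 tert-butyl (E)-2-iodo-4-[(4-methoxybenzyl)oxy]but-2-enoate, via alkenylalane 4 (not isolated)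
Conditions: i-Bu2AlH, HMPA, THF, 0 °C; then I2, −78 → 0 °C
Reagents that add atoms: iodine, II
Why: cis-hydroalumination of the ynoate with the i-Bu2AlH·HMPA complex puts aluminium on the α-carbon and hydride on the β-carbon from the same face, and iodinolysis of the C–Al bond with retention should give the α-iodo enoate with CH2OPMB cis to the ester, the geometry that C4=C5 needs.

**Step 3**
Reactants: 6 3-(trimethylsilyl)prop-2-ynal; 7 allenylboronic acid pinacol ester
Product: 9 (3S)-1-(trimethylsilyl)hexa-1,5-diyn-3-ol, via homopropargyl borate 8 (not isolated)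
Conditions: (S)-3,3′-bis(2,4,6-triisopropylphenyl)-1,1′-binaphthyl-2,2′-diyl hydrogen phosphate (5 mol%), 4 Å MS, toluene, −20 °C; aq. NaHCO3 work-up
Reagents that add atoms: none
Why: chiral phosphoric acid-catalysed propargylation of an aldehyde with an allenylboronate runs through a closed six-membered transition state in which the phosphate, hydrogen-bonded to a boronate oxygen, differentiates the aldehyde faces and so sets C8, and the non-enolisable ynal should behave like the enals for which the reaction is known.

**Step 4**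
Reactants: 9 (3S)-1-(trimethylsilyl)hexa-1,5-diyn-3-ol
Product: 10 (3S)-3-[(tert-butyldimethylsilyl)oxy]-1-(trimethylsilyl)hexa-1,5-diyne
Conditions: TBSCl, imidazole, DMF, 25 °C
Reagents that add atoms: tert-butyldimethylsilyl chloride, CC(C)(C)[Si](C)(C)Cl
Why: standard silylation of a secondary propargylic alcohol, which installs the bulky group that later steers the ring closure.

**Step 5**
Reactants: 10 (3S)-3-[(tert-butyldimethylsilyl)oxy]-1-(trimethylsilyl)hexa-1,5-diyne; 11 vinyl bromide
Product: 13 (3S,5E)-3-[(tert-butyldimethylsilyl)oxy]-5-methyl-1-(trimethylsilyl)octa-5,7-dien-1-yne, via alkenylalane 12 (not isolated)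
Conditions: AlMe3, Cp2ZrCl2 (20 mol%), CH2Cl2, 0 → 25 °C; then 11, Pd(PPh3)4 (5 mol%), ZnCl2 (20 mol%), THF, 25 °C
Reagents that add atoms: trimethylaluminium, C[Al](C)C
Why: zirconium-catalysed syn-carboalumination of the terminal alkyne (the silyl-capped alkyne is inert) places methyl on C10 and aluminium on C1 cis to each other, and the Negishi coupling of the alkenylalane with vinyl bromide goes with retention to give the (E)-trisubstituted C1=C10 alkene.

**Step 6**
Reactants: 13 (3S,5E)-3-[(tert-butyldimethylsilyl)oxy]-5-methyl-1-(trimethylsilyl)octa-5,7-dien-1-yne; 5 tert-butyl (E)-2-iodo-4-[(4-methoxybenzyl)oxy]but-2-enoate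
Product: 15 tert-butyl (2Z,5E,8S)-8-[(tert-butyldimethylsilyl)oxy]-2-{2-[(4-methoxybenzyl)oxy]ethylidene}-6-methyl-10-(trimethylsilyl)dec-5-en-9-ynoate, via alkylborane 14 (not isolated)
Conditions: 9-BBN, THF, 0 → 25 °C; then 5, PdCl2(dppf) (5 mol%), AsPh3, Cs2CO3, DMF–H2O, 25 °C
Reagents that add atoms: none
Why: 9-BBN hydroborates only the terminal vinyl group of the diene (boron on C3), and the B-alkyl Suzuki–Miyaura coupling with the α-iodo enoate goes with retention at the sp2 carbon, so C3–C4 is formed with CH2OPMB still cis to the ester.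

**Step 7**
Reactants: 15 the silyl-capped enynoate
Product: 16 tert-butyl (2Z,5E,8S)-8-[(tert-butyldimethylsilyl)oxy]-2-{2-[(4-methoxybenzyl)oxy]ethylidene}-6-methyldec-5-en-9-ynoate
Conditions: K2CO3, MeOH, 0 → 25 °C
Reagents that add atoms: none
Why: methanolysis of the alkynyl C–Si bond with K2CO3 is selective over the TBS ether, the PMB ether and the hindered tert-butyl ester.

**Step 8**
Reactants: 16 the terminal alkyne
Product: 18 1-tert-butyl 11-methyl (2Z,5E,8S)-8-[(tert-butyldimethylsilyl)oxy]-2-{2-[(4-methoxybenzyl)oxy]ethylidene}-6-methylundec-5-en-9-ynedioate, via lithium acetylide 17 (not isolated)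
Conditions: LiN(SiMe3)2, THF, −78 °C; ClCO2Me, −78 → −20 °C
Reagents that add atoms: methyl chloroformate, COC(=O)Cl
Why: deprotonation of the terminal alkyne and C-acylation of the acetylide with methyl chloroformate is a standard ynoate synthesis, and at −78 °C the silazide should not touch the hindered tert-butyl enoate.

**Step 9**
Reactants: 18 the ynoate
Product: 20 1-tert-butyl 11-methyl (2Z,5E,8S,9Z)-8-[(tert-butyldimethylsilyl)oxy]-2-{2-[(4-methoxybenzyl)oxy]ethylidene}-6-methyl-10-[(4,4,5,5-tetramethyl-1,3,2-dioxaborolan-2-yl)methyl]undeca-5,9-dienedioate, via alkenylalane 19 (not isolated)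
Conditions: i-Bu2AlH, HMPA, THF, 0 °C; then ICH2Bpin, 0 → 25 °C
Reagents that add atoms: 2-(iodomethyl)-4,4,5,5-tetramethyl-1,3,2-dioxaborolane, ICB1OC(C)(C)C(C)(C)O1
Why: the cis-hydroalumination of step 2 is chemoselective for the ynoate over the trisubstituted tert-butyl enoate, and C-alkylation of the α-aluminio enoate with ICH2Bpin with retention should give the allylboronate with C8 cis to the ester and trans to CH2B, the geometry that leads to the anti adduct.

**Step 10**
Reactants: 20 the allylboronate PMB ether
Product: 21 1-tert-butyl 11-methyl (2Z,5E,8S,9Z)-8-[(tert-butyldimethylsilyl)oxy]-2-(2-hydroxyethylidene)-6-methyl-10-[(4,4,5,5-tetramethyl-1,3,2-dioxaborolan-2-yl)methyl]undeca-5,9-dienedioate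
Conditions: DDQ, CH2Cl2–pH 7 buffer, 0 °C
Reagents that add atoms: none
Why: oxidative PMB cleavage with buffered DDQ leaves the silyl ether, the electron-poor allylboronate and both esters untouched, and the neutral medium avoids lactonisation of the (Z)-γ-hydroxy enoate.

**Step 11**
Reactants: 21 the allylic alcohol
Product: 22 1-tert-butyl 11-methyl (2Z,5E,8S,9Z)-8-[(tert-butyldimethylsilyl)oxy]-6-methyl-2-(2-oxoethylidene)-10-[(4,4,5,5-tetramethyl-1,3,2-dioxaborolan-2-yl)methyl]undeca-5,9-dienedioate
Conditions: Dess–Martin periodinane, pyridine, CH2Cl2, 0 °C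
Reagents that add atoms: none
Why: Dess–Martin oxidation of the primary allylic alcohol is neutral and fast, so the (Z)-enal should form without Z to E isomerisation, and the 2-(alkoxycarbonyl)allylboronate is too unreactive to add to the aldehyde at 0 °C without a catalyst.

**Step 12**
Reactants: 22 the open-chain (Z)-enal allylboronate
Product: 25 tert-butyl 8α-[(tert-butyldimethylsilyl)oxy]elema-1,3,11(13)-trien-12,6α-olid-15-oate, via ten-membered borate 23 (not isolated), via germacranolide 24 (not isolated)
Conditions: Sc(OTf)3 (20 mol%), 4 Å MS, toluene, 25 °C, slow addition of 22 (final 1 mM); then 2,6-lutidine, 105 °C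
Reagents that add atoms: none
Why: Proposed new method: Sc(OTf)3 activates the boronate so that the C6 aldehyde is allylated intramolecularly through a closed chair-like six-membered transition state (C7 attacks, C13 becomes the exocyclic methylene), the O6 borate lactonises onto the C12 methyl ester, and on heating the trans,trans-cyclodeca-1(10),4-diene undergoes a [3,3]-sigmatropic shift; the closest known reactions are the Sc(OTf)3-catalysed intermolecular allylboration of aldehydes with 2-(alkoxycarbonyl)allylboronates to α-methylene-γ-lactones, the CrCl2-mediated intramolecular allylation that closes this same bond in ten-membered germacranolides, and the thermal Cope rearrangement of germacranolides to elemanolides, whereas a medium-ring allylboration and its coupling to the Cope shift in one flask are not known. The ten-membered carbocycle closes by C6–C7 bond formation under pseudo-high dilution at 25 °C (cold enough that the open chain cannot undergo a premature acyclic Cope shift), the γ-lactone closes by 5-exo-trig acyl substitution, and the cyclohexane is made from the ten-membered ring by ring contraction, the transannular Cope shift joining C5 to C10 while C2–C3 breaks. C6 and C7 are set anti (trans-lactone) because C8 is trans to CH2B on C7=C11 and hence equatorial in the chair, and their absolute sense is set by C8: allylic 1,3-strain with the cis ester keeps H8 in the alkene plane, the ring carbon C9 must stay gauche to the forming bond, and the bulky OTBS group therefore lies anti to the incoming aldehyde. C5 and C10 are set by the chair transition state of the Cope shift within the crossed diene conformation that the trans-fused lactone enforces, which should place H5 α and the C10 methyl β as in the natural germacranolide to elemanolide series. The step needs ring closure over oligomerisation (slow addition), no acid-induced transannular cyclisation (the ester on C4 deactivates C4=C5 as a π-nucleophile and the Lewis acid is quenched with 2,6-lutidine before heating), and a Cope equilibrium on the elemane side, for which strain release of the cyclodecadiene and the ester on C4, which stabilises the diyl-like transition state and stays conjugated in the product, should suffice.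

**Step 13**
Reactants: 25 the 8α-silyloxy elemanolide
Product: 26 tert-butyl 8α-hydroxyelema-1,3,11(13)-trien-12,6α-olid-15-oate
Conditions: HF·pyridine, THF, 0 → 25 °C
Reagents that add atoms: none
Why: fluoride-mediated cleavage of the secondary TBS ether with HF·pyridine does not affect the tert-butyl ester, the lactone or the two acrylate units.

**Step 14**
Reactants: 26 the 8α-alcohol
Product: 27 tert-butyl 8-oxoelema-1,3,11(13)-trien-12,6α-olid-15-oate
Conditions: Dess–Martin periodinane, pyridine, CH2Cl2, 0 → 25 °C
Reagents that add atoms: none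
Why: Dess–Martin oxidation turns the equatorial 8α-alcohol, which has served as the control element, into the C8 ketone under non-basic conditions that avoid β-elimination of the lactone oxygen and epimerisation at C7.

**Step 15**
Reactants: 27 the 8-ketone
Product: 28 tert-butyl 8β-hydroxyelema-1,3,11(13)-trien-12,6α-olid-15-oate
Conditions: NaBH4, CeCl3·7H2O, MeOH, −78 °C
Reagents that add atoms: none
Why: Luche reduction is chemoselective for the ketone over the α-methylene lactone and the acrylate, and hydride should add from the α-face (equatorial attack) because axial attack is blocked by the syn-axial C10 methyl group, as in borohydride reductions of cyclohexanones with a 3-axial methyl group, which sets the axial 8β-alcohol.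

**Step 16**
Reactants: 28 the 8β-alcohol; 29 angelic acid
Product: 31 tert-butyl 8β-angeloyloxyelema-1,3,11(13)-trien-12,6α-olid-15-oate, via mixed anhydride 30 (not isolated)
Conditions: 2,4,6-trichlorobenzoyl chloride, Et3N, toluene, 25 °C; then 28, 80 °C
Reagents that add atoms: none
Why: Yamaguchi esterification through the mixed anhydride without DMAP acylates hindered secondary alcohols at the less hindered angeloyl carbonyl and should keep the (Z)-geometry, since no nucleophilic catalyst is present that could add reversibly to the angeloyl double bond.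

**Step 17**
Reactants: 31 the tert-butyl ester
Product: 32 8β-angeloyloxyelema-1,3,11(13)-trien-12,6α-olid-15-oic acid (CNP0256928.2)
Conditions: CF3CO2H, CH2Cl2, 0 °C
Reagents that add atoms: none
Why: acidolysis of the tert-butyl ester (loss of 2-methylpropene) frees the C15 acid without touching the lactone, the angelate or the alkenes at 0 °C.

**Compound list**

1 | 1-methoxy-4-[(prop-2-yn-1-yloxy)methyl]benzene (4-methoxybenzyl propargyl ether) | COc1ccc(COCC#C)cc1 | starting material
2 | lithium acetylide of 1 | COc1ccc(COCC#C[Li])cc1 | intermediate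
3 | tert-butyl 4-[(4-methoxybenzyl)oxy]but-2-ynoate | COc1ccc(COCC#CC(=O)OC(C)(C)C)cc1 | intermediate
4 | tert-butyl 2-(diisobutylalumanyl)-4-[(4-methoxybenzyl)oxy]but-2-enoate, CH2OPMB cis to the ester | COc1ccc(COC/C=C(/[Al](CC(C)C)CC(C)C)C(=O)OC(C)(C)C)cc1 | intermediate
5 | tert-butyl (E)-2-iodo-4-[(4-methoxybenzyl)oxy]but-2-enoate, CH2OPMB cis to the ester | COc1ccc(COC/C=C(/I)C(=O)OC(C)(C)C)cc1 | intermediate
6 | 3-(trimethylsilyl)prop-2-ynal | C[Si](C)(C)C#CC=O | starting material
7 | 4,4,5,5-tetramethyl-2-(propa-1,2-dien-1-yl)-1,3,2-dioxaborolane (allenylboronic acid pinacol ester) | C=C=CB1OC(C)(C)C(C)(C)O1 | starting material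
8 | pinacol borate of 9 | C#CC[C@H](OB1OC(C)(C)C(C)(C)O1)C#C[Si](C)(C)C | intermediate
9 | (3S)-1-(trimethylsilyl)hexa-1,5-diyn-3-ol | C#CC[C@H](O)C#C[Si](C)(C)C | intermediate
10 | (3S)-3-[(tert-butyldimethylsilyl)oxy]-1-(trimethylsilyl)hexa-1,5-diyne | C#CC[C@H](O[Si](C)(C)C(C)(C)C)C#C[Si](C)(C)C | intermediate
11 | bromoethene (vinyl bromide) | C=CBr | starting material
12 | (E)-alkenyl(dimethyl)alane from 10, Al on C1 cis to the new methyl on C10 | C[Al](C)/C=C(C)/C[C@H](O[Si](C)(C)C(C)(C)C)C#C[Si](C)(C)C | intermediate
13 | (3S,5E)-3-[(tert-butyldimethylsilyl)oxy]-5-methyl-1-(trimethylsilyl)octa-5,7-dien-1-yne | C=C/C=C(C)/C[C@H](O[Si](C)(C)C(C)(C)C)C#C[Si](C)(C)C | intermediate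
14 | B-alkyl-9-borabicyclo[3.3.1]nonane from 13, boron on the former terminal vinyl carbon (C3) | B1(C2CCCC1CCC2)CC/C=C(C)/C[C@H](O[Si](C)(C)C(C)(C)C)C#C[Si](C)(C)C | intermediate
15 | tert-butyl (2Z,5E,8S)-8-[(tert-butyldimethylsilyl)oxy]-2-{2-[(4-methoxybenzyl)oxy]ethylidene}-6-methyl-10-(trimethylsilyl)dec-5-en-9-ynoate | COc1ccc(COC/C=C(C(=O)OC(C)(C)C)/CC/C=C(C)/C[C@H](O[Si](C)(C)C(C)(C)C)C#C[Si](C)(C)C)cc1 | intermediate
16 | tert-butyl (2Z,5E,8S)-8-[(tert-butyldimethylsilyl)oxy]-2-{2-[(4-methoxybenzyl)oxy]ethylidene}-6-methyldec-5-en-9-ynoate | COc1ccc(COC/C=C(C(=O)OC(C)(C)C)/CC/C=C(C)/C[C@H](O[Si](C)(C)C(C)(C)C)C#C)cc1 | intermediate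
17 | lithium acetylide of 16 | COc1ccc(COC/C=C(C(=O)OC(C)(C)C)/CC/C=C(C)/C[C@H](O[Si](C)(C)C(C)(C)C)C#C[Li])cc1 | intermediate
18 | 1-tert-butyl 11-methyl (2Z,5E,8S)-8-[(tert-butyldimethylsilyl)oxy]-2-{2-[(4-methoxybenzyl)oxy]ethylidene}-6-methylundec-5-en-9-ynedioate | COc1ccc(COC/C=C(C(=O)OC(C)(C)C)/CC/C=C(C)/C[C@H](O[Si](C)(C)C(C)(C)C)C#CC(=O)OC)cc1 | intermediate
19 | α-(diisobutylalumanyl) enoate from 18, C8 cis to the methyl ester | COc1ccc(COC/C=C(C(=O)OC(C)(C)C)/CC/C=C(C)/C[C@H](O[Si](C)(C)C(C)(C)C)/C=C(/[Al](CC(C)C)CC(C)C)C(=O)OC)cc1 | intermediate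
20 | 1-tert-butyl 11-methyl (2Z,5E,8S,9Z)-8-[(tert-butyldimethylsilyl)oxy]-2-{2-[(4-methoxybenzyl)oxy]ethylidene}-6-methyl-10-[(4,4,5,5-tetramethyl-1,3,2-dioxaborolan-2-yl)methyl]undeca-5,9-dienedioate | COc1ccc(COC/C=C(C(=O)OC(C)(C)C)/CC/C=C(C)/C[C@H](O[Si](C)(C)C(C)(C)C)/C=C(C(=O)OC)/CB2OC(C)(C)C(C)(C)O2)cc1 | intermediate
21 | the 2-(2-hydroxyethylidene) analogue of 20 (free C6 alcohol, 2Z,5E,8S,9Z) | OC/C=C(C(=O)OC(C)(C)C)/CC/C=C(C)/C[C@H](O[Si](C)(C)C(C)(C)C)/C=C(C(=O)OC)/CB1OC(C)(C)C(C)(C)O1 | intermediate
22 | the 2-(2-oxoethylidene) analogue of 20 (C6 aldehyde cis to the tert-butyl ester, 2Z,5E,8S,9Z) | O=C/C=C(C(=O)OC(C)(C)C)/CC/C=C(C)/C[C@H](O[Si](C)(C)C(C)(C)C)/C=C(C(=O)OC)/CB1OC(C)(C)C(C)(C)O1 | intermediate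
23 | ten-membered pinacol borate: germacra-1(10),4,11(13)-triene with 6α-OBpin, 8α-OTBS, C12 methyl ester and C15 tert-butyl ester (6βH,7αH; ring bonds trans at both ring alkenes) | C/C1=C\CC/C(C(=O)OC(C)(C)C)=C/[C@@H](OB2OC(C)(C)C(C)(C)O2)[C@H](C(=C)C(=O)OC)[C@@H](O[Si](C)(C)C(C)(C)C)C1 | intermediate
24 | tert-butyl 8α-[(tert-butyldimethylsilyl)oxy]germacra-1(10),4,11(13)-trien-12,6α-olid-15-oate (6βH,7αH; ring bonds trans at both ring alkenes) | C/C1=C\CC/C(C(=O)OC(C)(C)C)=C/[C@H]2OC(=O)C(=C)[C@@H]2[C@@H](O[Si](C)(C)C(C)(C)C)C1 | intermediate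
25 | tert-butyl 8α-[(tert-butyldimethylsilyl)oxy]elema-1,3,11(13)-trien-12,6α-olid-15-oate (5αH,6βH,7αH,10β-methyl) | C=C[C@]1(C)C[C@H](O[Si](C)(C)C(C)(C)C)[C@H]2C(=C)C(=O)O[C@@H]2[C@H]1C(=C)C(=O)OC(C)(C)C | intermediate
26 | tert-butyl 8α-hydroxyelema-1,3,11(13)-trien-12,6α-olid-15-oate | C=C[C@]1(C)C[C@H](O)[C@H]2C(=C)C(=O)O[C@@H]2[C@H]1C(=C)C(=O)OC(C)(C)C | intermediate
27 | tert-butyl 8-oxoelema-1,3,11(13)-trien-12,6α-olid-15-oate | C=C[C@]1(C)CC(=O)[C@H]2C(=C)C(=O)O[C@@H]2[C@H]1C(=C)C(=O)OC(C)(C)C | intermediate
28 | tert-butyl 8β-hydroxyelema-1,3,11(13)-trien-12,6α-olid-15-oate | C=C[C@]1(C)C[C@@H](O)[C@H]2C(=C)C(=O)O[C@@H]2[C@H]1C(=C)C(=O)OC(C)(C)C | intermediate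
29 | angelic acid, (Z)-2-methylbut-2-enoic acid | C/C=C(/C)C(=O)O | starting material
30 | angelic 2,4,6-trichlorobenzoic anhydride | C/C=C(/C)C(=O)OC(=O)c1c(Cl)cc(Cl)cc1Cl | intermediate
31 | tert-butyl 8β-angeloyloxyelema-1,3,11(13)-trien-12,6α-olid-15-oate | C=C[C@]1(C)C[C@@H](OC(=O)/C(C)=C\C)[C@H]2C(=C)C(=O)O[C@@H]2[C@H]1C(=C)C(=O)OC(C)(C)C | intermediate
32 | 8β-angeloyloxyelema-1,3,11(13)-trien-12,6α-olid-15-oic acid, (5R,6R,7R,8R,10S) in elemane numbering | C=C[C@]1(C)C[C@@H](OC(=O)/C(C)=C\C)[C@H]2C(=C)C(=O)O[C@@H]2[C@H]1C(=C)C(=O)O | target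

**Step count and risks**

Total step count: 17 (steps 1–2 make the western iodide 5; steps 3–17 form the main line).
Longest linear sequence: 15 steps (6 and 7 to 32, steps 3–17).

Step 12 (proposed new method) is the riskiest. Intermolecular allylboration may outrun the ten-membered ring closure. The aldehyde may add to the other face of the allyl unit if C8 controls the ten-membered transition state less well than assumed. The Cope equilibrium may also stall at the germacranolide stage. The fallback uses known chemistry and sets out from 18. The alkenylalane 19 is trapped with monomeric formaldehyde instead of ICH2Bpin to give the allylic alcohol F1. CBr4/PPh3 converts F1 into the allylic bromide F2, buffered DDQ gives the hydroxy bromide F3, and Dess–Martin oxidation gives the bromo aldehyde F4. A CrCl2-mediated intramolecular allylation of the Nozaki–Hiyama–Kishi type (THF, 25 °C, high dilution), the known way to close C6–C7 of germacranolides, gives the ten-membered hydroxy ester F5. F5 lactonises with PPTS to the germacranolide 24, which is isolated here. Heating 24 in toluene or xylene, the known thermal Cope rearrangement of germacranolides, comes back to the route at 25.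

Step 9 may fail through loss of the kinetic alkene geometry of the aluminium intermediate (isomerisation through the allenoate form) before it is alkylated, or through O-alkylation or partial reduction of the esters. The fallback sets out from 18. Hydroalumination as before followed by iodine, exactly as in step 2, gives the α-iodo enoate F6. Palladium-catalysed Negishi coupling of F6 with (pinacolatoboryl)methylzinc iodide (from ICH2Bpin and zinc dust) goes with retention and comes back to the route at 20.

Step 16 may fail through slow acylation of the axial 8β-alcohol, which is shielded by the syn-axial C10 methyl group, and through isomerisation of the angeloyl double bond to the tigloyl geometry under forcing conditions. The fallback sets out from 28. The alcohol is esterified with 2-[bis(2,2,2-trifluoroethoxy)phosphoryl]propanoic acid (N,N′-diisopropylcarbodiimide, DMAP), which can be forced because the acyl donor has no isomerisable alkene; this gives the phosphonopropionate ester F7. A Still–Gennari olefination of F7 with acetaldehyde (KN(SiMe3)2, 18-crown-6, THF, −78 °C) builds the (Z)-2-methylbut-2-enoate on the ester and comes back to the route at 31.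

**Further compounds**

F1 | step 12 | C13 alcohol: the 10-(hydroxymethyl) analogue of 20 (C8 cis to the methyl ester) | COc1ccc(COC/C=C(C(=O)OC(C)(C)C)/CC/C=C(C)/C[C@H](O[Si](C)(C)C(C)(C)C)/C=C(C(=O)OC)/CO)cc1
F2 | step 12 | C13 bromide: the 10-(bromomethyl) analogue of 20 | COc1ccc(COC/C=C(C(=O)OC(C)(C)C)/CC/C=C(C)/C[C@H](O[Si](C)(C)C(C)(C)C)/C=C(C(=O)OC)/CBr)cc1
F3 | step 12 | hydroxy bromide: the 10-(bromomethyl) analogue of 21 | OC/C=C(C(=O)OC(C)(C)C)/CC/C=C(C)/C[C@H](O[Si](C)(C)C(C)(C)C)/C=C(C(=O)OC)/CBr
F4 | step 12 | bromo aldehyde: the 10-(bromomethyl) analogue of 22 | O=C/C=C(C(=O)OC(C)(C)C)/CC/C=C(C)/C[C@H](O[Si](C)(C)C(C)(C)C)/C=C(C(=O)OC)/CBr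
F5 | step 12 | ten-membered hydroxy ester: the 6α-hydroxy analogue of 23 | C/C1=C\CC/C(C(=O)OC(C)(C)C)=C/[C@@H](O)[C@H](C(=C)C(=O)OC)[C@@H](O[Si](C)(C)C(C)(C)C)C1
F6 | step 9 | α-iodo enoate: the 10-iodo analogue of 20 without the CH2Bpin group (iodine trans to C8) | COc1ccc(COC/C=C(C(=O)OC(C)(C)C)/CC/C=C(C)/C[C@H](O[Si](C)(C)C(C)(C)C)/C=C(/I)C(=O)OC)cc1
F7 | step 16 | 8β-{2-[bis(2,2,2-trifluoroethoxy)phosphoryl]propanoyloxy} analogue of 28 (both epimers at the phosphonate carbon) | C=C[C@]1(C)C[C@@H](OC(=O)C(C)P(=O)(OCC(F)(F)F)OCC(F)(F)F)[C@H]2C(=C)C(=O)O[C@@H]2[C@H]1C(=C)C(=O)OC(C)(C)C
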